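Everything rests on the C1–C8 disconnection and on a hidden symmetry. Without the C1 prenyl and C3 aroyl groups, ring A (C1–C2–C3–C4–C5–C9) has a mirror plane through C2 and C5. In the key step, one of the two diastereotopic enol ethers of a 6,6-dialkyl-1,5-dimethoxycyclohexa-1,4-diene opens a formyl-activated cyclopropane at its quaternary carbon C8, with inversion. This single operation closes ring B (C1–C9–C5–C6–C7–C8), sets C1, C5 and C8, and releases the aldehyde that becomes the homoprenyl chain. The precursor is a simple cyclohexadiene bearing a lavandulyl chain whose isopropenyl group has been cyclopropanated.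

Key step: step 10

Remark: C1–C9 are the bicyclo[3.3.1]nonane locants of the target (C1 next to C8), C10–C12 are the first three carbons of the C8 side chain, prenyl means 3-methylbut-2-enyl, and the target is taken as one tautomer of its enolised C2/C4 diketone.

Step 1
Reactants: 1 1,5-dimethoxycyclohexa-1,4-diene; 2 prenyl bromide
Product: 4 1,5-dimethoxy-6-prenylcyclohexa-1,4-diene, via lithiated diene 3 (not isolated)
Conditions: t-BuLi, THF, HMPA, −78 °C; then 2, −78 °C to rt
Reagents that add atoms: none
Why: Carbanion alkylation of a Birch-type diene: t-BuLi removes the C6 proton flanked by both enol ethers, and the cyclohexadienyl anion should be alkylated at this central carbon by the allylic bromide, with no stereocenter formed.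

Step 2
Reactants: 5 (S)-4-benzyloxazolidin-2-one; 6 3-methylbut-2-enoyl chloride
Product: 8 (S)-4-benzyl-3-(3-methylbut-2-enoyl)oxazolidin-2-one, via lithium oxazolidinide 7 (not isolated)
Conditions: n-BuLi, THF, −78 °C; then 6, −78 to 0 °C
Reagents that add atoms: none
Why: N-Acylation of the lithiated Evans auxiliary by the acid chloride is a standard imide synthesis and leaves the stereocenter of the auxiliary untouched.

Step 3
Reactants: 8 (S)-4-benzyl-3-(3-methylbut-2-enoyl)oxazolidin-2-one; 2 prenyl bromide
Product: 10 (S)-4-benzyl-3-[(2S)-5-methyl-2-(prop-1-en-2-yl)hex-4-enoyl]oxazolidin-2-one, via sodium dienolate 9 (not isolated)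
Conditions: NaN(SiMe3)2, THF, −78 °C; then 2, −78 to −40 °C
Reagents that add atoms: none
Why: Deconjugative Evans alkylation: γ-deprotonation gives the chelated Z-dienolate, which should react at its α-carbon on the face opposite the benzyl group, so the auxiliary sets C7.

Step 4
Reactants: 10 (S)-4-benzyl-3-[(2S)-5-methyl-2-(prop-1-en-2-yl)hex-4-enoyl]oxazolidin-2-one
Product: 11 (S)-lavandulol
Conditions: LiBH4, H2O (1 equiv), Et2O, 0 °C
Reagents that add atoms: none
Why: Reductive cleavage of the N-acyl oxazolidinone by borohydride attacks the exocyclic carbonyl, frees the auxiliary and does not touch C7 or the alkenes.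

Step 5
Reactants: 11 (S)-lavandulol
Product: 12 (S)-lavandulyl bromide
Conditions: CBr4, PPh3, CH2Cl2, 0 °C
Reagents that add atoms: carbon tetrabromide, BrC(Br)(Br)Br
Why: Appel reaction: the primary alcohol is displaced through its alkoxyphosphonium salt under neutral conditions, so the neighbouring C7 and both alkenes stay as they are.

Step 6
Reactants: 12 (S)-lavandulyl bromide; 13 tert-butyl diazoacetate
Product: 14 tert-butyl (1S,2S)-2-[(2S)-1-bromo-5-methylhex-4-en-2-yl]-2-methylcyclopropane-1-carboxylate
Conditions: 13 (slow addition), CuOTf·0.5C6H6 (cat.), 2,2'-(propane-2,2-diyl)bis[(4R)-4-tert-butyl-4,5-dihydrooxazole] (cat.), CH2Cl2, rt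
Reagents that add atoms: none
Why: Asymmetric cyclopropanation by a monovalent copper carbene: the 1,1-disubstituted alkene should react ahead of the trisubstituted one, the ligand fixes C11, and the preference of the bulky ester for the side away from the branched C7 substituent then fixes C8, any cis isomer being removed by chromatography.

Step 7
Reactants: 4 1,5-dimethoxy-6-prenylcyclohexa-1,4-diene; 14 tert-butyl (1S,2S)-2-[(2S)-1-bromo-5-methylhex-4-en-2-yl]-2-methylcyclopropane-1-carboxylate
Product: 16 6,6-dialkyl diene tert-butyl ester, via lithiated prenyl diene 15 (not isolated)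
Conditions: t-BuLi, THF, HMPA, −78 °C; then 14, −78 °C to rt
Reagents that add atoms: none
Why: Second carbanion alkylation of the diene: the tertiary cyclohexadienyl anion should displace the primary bromide faster than it attacks the hindered tert-butyl ester, and the new quaternary C5 is not yet a stereocenter because the ring keeps its mirror plane.

Step 8
Reactants: 16 6,6-dialkyl diene tert-butyl ester
Product: 17 6,6-dialkyl diene cyclopropylmethanol
Conditions: LiAlH4, Et2O, 0 °C; aq. NaOH work-up
Reagents that add atoms: none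
Why: Hydride reduction of the ester to the primary alcohol leaves enol ethers, alkenes and the cyclopropane untouched, and the basic work-up protects the enol ethers.

Step 9
Reactants: 17 6,6-dialkyl diene cyclopropylmethanol
Product: 18 6,6-dialkyl diene cyclopropanecarbaldehyde
Conditions: Pr4NRuO4 (cat.), N-methylmorpholine N-oxide, 4 Å molecular sieves, CH2Cl2, rt
Reagents that add atoms: none
Why: Ley–Griffith oxidation runs under neutral, water-free conditions, so it should stop at the aldehyde and spare the acid-labile enol ethers, and epimerisation at C11 would be harmless because C11 stops being a stereocenter in the next step.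

Step 10
Reactants: 18 6,6-dialkyl diene cyclopropanecarbaldehyde
Product: 20 bicyclic keto aldehyde, via methoxycarbenium triflate 19 (not isolated)
Conditions: Me3SiOTf, 2,6-di-tert-butyl-4-methylpyridine, CH2Cl2, −78 to −40 °C; then aq. NaHCO3, rt
Reagents that add atoms: water, O
Why: Me3SiOTf silylates the formyl oxygen, the cyclopropyl-conjugated oxocarbenium ion polarises the C8–C11 bond, the enol ether carbon C1 attacks the fully substituted C8 from the rear while C11 leaves as part of a silyl enol ether (19), and water then converts the C9 methoxycarbenium ion into the ketone and the silyl enol ether into the aldehyde. The closest known reaction type is the Lewis acid ring opening of a carbonyl-activated (donor–acceptor) cyclopropane by an enol ether, a homo-Mukaiyama–Michael reaction, together with the stereoinvertive substitution known for quaternary carbons of cyclopropyl carbonyl compounds. Ring B (C1–C9–C5–C6–C7–C8) closes in the 6-exo-tet mode through a chair-like transition state, the breaking C8–C11 bond lying outside the new ring. C8 is controlled by inversion of the cyclopropane carbon set in step 6, and C1 and C5 arise together from the choice between the two diastereotopic enol ethers, which C7 controls because attack through the C9=C1 enol ether keeps the C7 prenyl group and C10 equatorial and only the small methyl group axial, whereas the other enol ether would force both large groups axial. The step needs site selectivity for C8 over C10 and over the formyl carbon, secured by the tertiary cation character of C8 and by six-membered against seven- or eight-membered ring formation, and it needs the zwitterion not to collapse to a cyclopentane, which is excluded because C10 ends up antiperiplanar to the C1–C9 bond.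

Step 11
Reactants: 20 bicyclic keto aldehyde
Product: 21 4-methoxy-8-methyl-8-(4-methylpent-3-enyl)-5,7-diprenylbicyclo[3.3.1]non-3-en-9-one
Conditions: i-PrPPh3I, n-BuLi, THF, 0 °C; then 20, −78 to 0 °C
Reagents that add atoms: isopropyltriphenylphosphonium iodide, CC(C)[P+](c1ccccc1)(c1ccccc1)c1ccccc1.[I-]
Why: Wittig olefination: the unstabilised ylide should react with the unhindered aldehyde far faster than with the C9 ketone flanked by two bridgeheads, and the symmetric ylide terminus raises no question of alkene geometry.

Step 12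
Reactants: 21 4-methoxy-8-methyl-8-(4-methylpent-3-enyl)-5,7-diprenylbicyclo[3.3.1]non-3-en-9-one
Product: 22 4-methoxy-8-methyl-8-(4-methylpent-3-enyl)-5,7-diprenylbicyclo[3.3.1]non-3-ene-2,9-dione
Conditions: Pd(OH)2/C (cat.), t-BuOOH, K2CO3, CH2Cl2, 4 °C
Reagents that add atoms: tert-butyl hydroperoxide, CC(C)(C)OO
Why: Radical allylic oxidation by tert-butylperoxy radicals: the C2 methylene gives the only allyl radical that is also stabilised by the C4 methoxy group, so it should be oxidised ahead of the prenyl positions to the vinylogous ester.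

Step 13
Reactants: 22 4-methoxy-8-methyl-8-(4-methylpent-3-enyl)-5,7-diprenylbicyclo[3.3.1]non-3-ene-2,9-dione
Product: 24 3-trimethylsilyl vinylogous ester, via C3 vinyllithium 23 (not isolated)
Conditions: Me3SiCl then LiN(i-Pr)2, THF, −78 °C
Reagents that add atoms: chlorotrimethylsilane, C[Si](C)(C)Cl
Why: Vinyl lithiation under in situ quench: the C3–H between carbonyl and methoxy group is the kinetically most acidic site, and its silylation blocks it for the next step.

Step 14
Reactants: 24 3-trimethylsilyl vinylogous ester; 2 prenyl bromide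
Product: 26 1,5,7-triprenyl 3-trimethylsilyl vinylogous ester, via bridgehead lithium 25 (not isolated)
Conditions: LiN(i-Pr)2, THF, −78 to −40 °C; then 2, −78 to 0 °C
Reagents that add atoms: none
Why: Bridgehead lithiation and alkylation: once C3 is blocked the amide base can only remove the C1 proton flanked by the C2 and C9 carbonyl groups, and the pyramidal bridgehead carbanion must be alkylated with retention, so C1 keeps the configuration set in step 10.

Step 15
Reactants: 26 1,5,7-triprenyl 3-trimethylsilyl vinylogous ester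
Product: 27 4-methoxy-8-methyl-8-(4-methylpent-3-enyl)-1,5,7-triprenylbicyclo[3.3.1]non-3-ene-2,9-dione
Conditions: Bu4NF, THF, 0 °C
Reagents that add atoms: none
Why: Fluoride-induced protodesilylation of the α-silyl enone removes the blocking group under conditions that leave the vinylogous ester and the ketones alone.

Step 16
Reactants: 27 4-methoxy-8-methyl-8-(4-methylpent-3-enyl)-1,5,7-triprenylbicyclo[3.3.1]non-3-ene-2,9-dione; 28 3-acetoxybenzoyl chloride
Product: 30 3-(3-acetoxybenzoyl) vinylogous ester, via C3 vinyllithium 29 (not isolated)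
Conditions: lithium 2,2,6,6-tetramethylpiperidide (from the amine and n-BuLi), THF, −78 °C; then 28, −78 °C
Reagents that add atoms: none
Why: Vinyl lithiation at C3 followed by acylation installs the aroyl group, because the acid chloride is far more electrophilic than its own aryl acetate and the hindered amine by-product does not consume it.

Step 17
Reactants: 30 3-(3-acetoxybenzoyl) vinylogous ester
Product: 31 target CNP0406274.2
Conditions: LiOH, 1,4-dioxane/H2O, 90 °C; then dilute HCl
Reagents that add atoms: lithium hydroxide, [Li+].[OH-]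
Why: Hydroxide cleaves the vinylogous methyl ester by addition and elimination at C4 and saponifies the aryl acetate in the same pot, and acidification gives the enolised triketone without touching the four stereocenters, none of which can epimerise.

Compound list
1 | 1,5-dimethoxycyclohexa-1,4-diene | COC1=CCC=C(OC)C1 | starting material
2 | prenyl bromide (1-bromo-3-methylbut-2-ene) | CC(C)=CCBr | starting material
3 | 6-lithio-1,5-dimethoxycyclohexa-1,4-diene | COC1=CCC=C(OC)C1[Li] | intermediate
4 | 1,5-dimethoxy-6-prenylcyclohexa-1,4-diene | COC1=CCC=C(OC)C1CC=C(C)C | intermediate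
5 | (S)-4-benzyloxazolidin-2-one | O=C1N[C@@H](Cc2ccccc2)CO1 | starting material
6 | 3-methylbut-2-enoyl chloride | CC(C)=CC(=O)Cl | starting material
7 | N-lithio-(S)-4-benzyloxazolidin-2-one | O=C1N([Li])[C@@H](Cc2ccccc2)CO1 | intermediate
8 | (S)-4-benzyl-3-(3-methylbut-2-enoyl)oxazolidin-2-one | CC(C)=CC(=O)N1[C@@H](Cc2ccccc2)COC1=O | intermediate
9 | sodium Z-dienolate of 8 (enolate oxygen cis to the isopropenyl group) | C=C(C)/C=C(\[O-])N1[C@@H](Cc2ccccc2)COC1=O.[Na+] | intermediate
10 | (S)-4-benzyl-3-[(2S)-5-methyl-2-(prop-1-en-2-yl)hex-4-enoyl]oxazolidin-2-one | C=C(C)[C@H](CC=C(C)C)C(=O)N1[C@@H](Cc2ccccc2)COC1=O | intermediate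
11 | (S)-lavandulol, (2S)-5-methyl-2-(prop-1-en-2-yl)hex-4-en-1-ol | C=C(C)[C@H](CC=C(C)C)CO | intermediate
12 | (S)-lavandulyl bromide, the primary bromide of 11 | C=C(C)[C@H](CC=C(C)C)CBr | intermediate
13 | tert-butyl diazoacetate | CC(C)(C)OC(=O)C=[N+]=[N-] | starting material
14 | tert-butyl (1S,2S)-2-[(2S)-1-bromo-5-methylhex-4-en-2-yl]-2-methylcyclopropane-1-carboxylate (ester cis to the ring methyl, trans to the branched chain) | CC(C)(C)OC(=O)[C@H]1C[C@]1(C)[C@H](CC=C(C)C)CBr | intermediate
15 | 6-lithio-1,5-dimethoxy-6-prenylcyclohexa-1,4-diene | COC1=CCC=C(OC)C1([Li])CC=C(C)C | intermediate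
16 | tert-butyl (1S,2R)-2-{(2R)-1-[2,6-dimethoxy-1-prenylcyclohexa-2,5-dien-1-yl]-5-methylhex-4-en-2-yl}-2-methylcyclopropane-1-carboxylate (same spatial arrangement as in 14) | COC1=CCC=C(OC)C1(CC=C(C)C)C[C@@H](CC=C(C)C)[C@@]2(C)C[C@@H]2C(=O)OC(C)(C)C | intermediate
17 | cyclopropylmethanol from 16 (CH2OH in place of the ester, stereocenters unchanged) | COC1=CCC=C(OC)C1(CC=C(C)C)C[C@@H](CC=C(C)C)[C@@]2(C)C[C@@H]2CO | intermediate
18 | cyclopropanecarbaldehyde from 17 (CHO in place of CH2OH, stereocenters unchanged) | COC1=CCC=C(OC)C1(CC=C(C)C)C[C@@H](CC=C(C)C)[C@@]2(C)C[C@@H]2C=O | intermediate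
19 | bicyclic C9 methoxycarbenium triflate carrying the C11=C12 trimethylsilyl enol ether on C10 (target configuration at C1, C5, C7, C8) | C[Si](C)(C)OC=CC[C@@]1(C)[C@H](CC=C(C)C)C[C@]2(CC=C(C)C)C(=[O+]C)[C@H]1CC=C2OC.[O-]S(=O)(=O)C(F)(F)F | intermediate
20 | 3-[4-methoxy-8-methyl-9-oxo-5,7-diprenylbicyclo[3.3.1]non-3-en-8-yl]propanal (target configuration at C1, C5, C7, C8; C7 prenyl and C8 chain equatorial, C8 methyl axial) | O=CCC[C@@]1(C)[C@H](CC=C(C)C)C[C@]2(CC=C(C)C)C(=O)[C@H]1CC=C2OC | intermediate
21 | 4-methoxy-8-methyl-8-(4-methylpent-3-enyl)-5,7-diprenylbicyclo[3.3.1]non-3-en-9-one (target configuration) | CC(C)=CCC[C@@]1(C)[C@H](CC=C(C)C)C[C@]2(CC=C(C)C)C(=O)[C@H]1CC=C2OC | intermediate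
22 | 4-methoxy-8-methyl-8-(4-methylpent-3-enyl)-5,7-diprenylbicyclo[3.3.1]non-3-ene-2,9-dione (target configuration) | CC(C)=CCC[C@@]1(C)[C@H](CC=C(C)C)C[C@]2(CC=C(C)C)C(=O)[C@H]1C(=O)C=C2OC | intermediate
23 | 3-lithio derivative of 22 | CC(C)=CCC[C@@]1(C)[C@H](CC=C(C)C)C[C@]2(CC=C(C)C)C(=O)[C@H]1C(=O)C([Li])=C2OC | intermediate
24 | 3-trimethylsilyl derivative of 22 | CC(C)=CCC[C@@]1(C)[C@H](CC=C(C)C)C[C@]2(CC=C(C)C)C(=O)[C@H]1C(=O)C([Si](C)(C)C)=C2OC | intermediate
25 | 1-lithio derivative of 24 (bridgehead lithium) | CC(C)=CCC[C@@]1(C)[C@H](CC=C(C)C)C[C@]2(CC=C(C)C)C(=O)[C@@]1([Li])C(=O)C([Si](C)(C)C)=C2OC | intermediate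
26 | 4-methoxy-8-methyl-8-(4-methylpent-3-enyl)-1,5,7-triprenyl-3-trimethylsilylbicyclo[3.3.1]non-3-ene-2,9-dione (target configuration) | CC(C)=CCC[C@@]1(C)[C@H](CC=C(C)C)C[C@]2(CC=C(C)C)C(=O)[C@@]1(CC=C(C)C)C(=O)C([Si](C)(C)C)=C2OC | intermediate
27 | 4-methoxy-8-methyl-8-(4-methylpent-3-enyl)-1,5,7-triprenylbicyclo[3.3.1]non-3-ene-2,9-dione (target configuration) | CC(C)=CCC[C@@]1(C)[C@H](CC=C(C)C)C[C@]2(CC=C(C)C)C(=O)[C@@]1(CC=C(C)C)C(=O)C=C2OC | intermediate
28 | 3-acetoxybenzoyl chloride | CC(=O)Oc1cccc(C(=O)Cl)c1 | starting material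
29 | 3-lithio derivative of 27 | CC(C)=CCC[C@@]1(C)[C@H](CC=C(C)C)C[C@]2(CC=C(C)C)C(=O)[C@@]1(CC=C(C)C)C(=O)C([Li])=C2OC | intermediate
30 | 3-(3-acetoxybenzoyl)-4-methoxy-8-methyl-8-(4-methylpent-3-enyl)-1,5,7-triprenylbicyclo[3.3.1]non-3-ene-2,9-dione (target configuration) | CC(C)=CCC[C@@]1(C)[C@H](CC=C(C)C)C[C@]2(CC=C(C)C)C(=O)[C@@]1(CC=C(C)C)C(=O)C(C(=O)c1cccc(OC(C)=O)c1)=C2OC | intermediate
31 | (1S,5S,7R,8S)-4-hydroxy-3-(3-hydroxybenzoyl)-8-methyl-8-(4-methylpent-3-enyl)-1,5,7-triprenylbicyclo[3.3.1]non-3-ene-2,9-dione | CC(C)=CCC[C@@]1(C)[C@H](CC=C(C)C)C[C@]2(CC=C(C)C)C(=O)[C@@]1(CC=C(C)C)C(=O)C(C(=O)c1cccc(O)c1)=C2O | target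

Total step count: 17. Longest linear sequence: 16 steps (steps 2 to 17).

Steps most likely to fail

Step 10. The single formyl group may polarise the C8–C11 bond too weakly. Ring opening may also end in proton loss or in dihydrofuran formation before C1 arrives, which would erode the stereochemical transfer at C8. The fallback moves the closure to the cyclopropylcarbinyl cation manifold.
- It sets out from alcohol 17. Tf2O and 2,6-di-tert-butyl-4-methylpyridine in CH2Cl2 at −78 °C ionise the primary carbinol.
- The enol ether attacks C8 with the same inversion while C11–C12 becomes a vinyl group (cyclopropylcarbinyl to homoallyl substitution). Aqueous NaHCO3 then gives the C8-allyl ketone F1.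
- 9-BBN followed by NaBO3 turns the only monosubstituted alkene into the primary alcohol F2.
- Oxidation by Pr4NRuO4 and N-methylmorpholine N-oxide comes back to the route at keto aldehyde 20.

Step 7. Substitution at the β-branched bromide may be slower than elimination across C6–C7, or slower than attack of the tertiary carbanion on the ester. The fallback inverts the order of the two alkylations. The hindered electrophile then meets the unhindered anion, and the quaternary centre is made with prenyl bromide.
- It sets out from 14. i-Bu2AlH reduces the ester to the bromo alcohol F3, and t-BuMe2SiCl with imidazole gives the silyl ether F4.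
- Lithiated diene 3 is alkylated by F4 to the monoalkyl diene F5.
- A second deprotonation by t-BuLi and addition of 2 give the dialkyl diene F6.
- Bu4NF frees alcohol 17, where the route is rejoined.

Step 14. The bridgehead carbanion next to the quaternary C8 may be alkylated too slowly and decay by proton return. The fallback traps it with a carbonyl electrophile and builds the prenyl group afterwards.
- It sets out from 24. Bridgehead lithium 25 is quenched by acrolein to the allylic alcohol F7, whose carbinol configuration is irrelevant.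
- Ac2O in pyridine gives the acetate F8.
- Pd(PPh3)4 and HCO2NH4 deliver hydride to the inner allyl terminus to give the C1-allyl compound F9.
- Cross metathesis with 2-methylbut-2-ene (second-generation Grubbs catalyst) comes back to the route at 26.

Further compounds
F1 | step 10 | 8-allyl-4-methoxy-8-methyl-5,7-diprenylbicyclo[3.3.1]non-3-en-9-one (target configuration at C1, C5, C7, C8) | C=CC[C@@]1(C)[C@H](CC=C(C)C)C[C@]2(CC=C(C)C)C(=O)[C@H]1CC=C2OC
F2 | step 10 | 8-(3-hydroxypropyl)-4-methoxy-8-methyl-5,7-diprenylbicyclo[3.3.1]non-3-en-9-one (target configuration at C1, C5, C7, C8) | OCCC[C@@]1(C)[C@H](CC=C(C)C)C[C@]2(CC=C(C)C)C(=O)[C@H]1CC=C2OC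
F3 | step 7 | {(1S,2S)-2-[(2S)-1-bromo-5-methylhex-4-en-2-yl]-2-methylcyclopropyl}methanol | OC[C@H]1C[C@]1(C)[C@H](CC=C(C)C)CBr
F4 | step 7 | tert-butyldimethylsilyl ether of F3 | CC(C)(C)[Si](C)(C)OC[C@H]1C[C@]1(C)[C@H](CC=C(C)C)CBr
F5 | step 7 | 1,5-dimethoxycyclohexa-1,4-diene carrying at C6 only the silyl-protected cyclopropyl chain (stereocenters as in F4) | COC1=CCC=C(OC)C1C[C@@H](CC=C(C)C)[C@@]2(C)C[C@@H]2CO[Si](C)(C)C(C)(C)C
F6 | step 7 | tert-butyldimethylsilyl ether of 17 | COC1=CCC=C(OC)C1(CC=C(C)C)C[C@@H](CC=C(C)C)[C@@]2(C)C[C@@H]2CO[Si](C)(C)C(C)(C)C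
F7 | step 14 | 1-(1-hydroxyprop-2-enyl) derivative of 24 (carbinol carbon unassigned) | CC(C)=CCC[C@@]1(C)[C@H](CC=C(C)C)C[C@]2(CC=C(C)C)C(=O)[C@@]1(C(O)C=C)C(=O)C([Si](C)(C)C)=C2OC
F8 | step 14 | acetate of F7 | CC(C)=CCC[C@@]1(C)[C@H](CC=C(C)C)C[C@]2(CC=C(C)C)C(=O)[C@@]1(C(OC(C)=O)C=C)C(=O)C([Si](C)(C)C)=C2OC
F9 | step 14 | 1-allyl derivative of 24 | CC(C)=CCC[C@@]1(C)[C@H](CC=C(C)C)C[C@]2(CC=C(C)C)C(=O)[C@@]1(CC=C)C(=O)C([Si](C)(C)C)=C2OC
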